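**Retrosynthetic overview**
- Cut both aryl ketone C–C bonds last: verbenachalcone ⇒ a diaryl ether bis(propanoic acid) + two resorcinol units (double Friedel–Crafts acylation, no protecting groups).
- Cut the diaryl ether C–O bond (key bond, new step): ⇒ methyl dihydroferulate as the O–H partner + the ortho-quinone diazide of the other ring as the carbene partner. The carbon bearing N2 fixes the regiochemistry, and the ortho OH appears unprotected.
- Quinone diazide ⇒ ortho-aminophenol ⇒ ortho-nitrophenol ⇒ methyl 3-(4-hydroxyphenyl)propanoate.
- No ring is built, since all four benzene rings are bought. Ring B' (phenol ring) is joined to ring B (methoxy ring) first, then the two resorcinol rings A and A' are attached together in the last step.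

Assumption: the target SMILES holds no stereocentre and no stereogenic double bond, so the compound is achiral and the route only has to deliver the given constitution.

**Step 1**
Reactants: 1 methyl 3-(4-hydroxyphenyl)propanoate
Product: 2 methyl 3-(4-hydroxy-3-nitrophenyl)propanoate
Conditions: 65% HNO3 (1.05 equiv), AcOH, 10 °C to rt, 1 h
Reagents that add atoms: nitric acid, O[N+](=O)[O-]
Why: Electrophilic aromatic nitration goes ortho to the OH group because the para position carries the side chain, and the first nitro group deactivates the ring against a second one; no stereocentre is formed.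

**Step 2**
Reactants: 2 methyl 3-(4-hydroxy-3-nitrophenyl)propanoate
Product: 3 methyl 3-(3-amino-4-hydroxyphenyl)propanoate
Conditions: H2 (1 atm), 10% Pd/C, MeOH, rt, 3 h; used at once
Reagents that add atoms: none
Why: Heterogeneous catalytic hydrogenation reduces the nitroarene to the aniline and leaves the methyl ester, phenol and arene untouched; no stereocentre is formed.

**Step 3**
Reactants: 3 methyl 3-(3-amino-4-hydroxyphenyl)propanoate
Product: 5 methyl 3-(3-diazo-4-oxocyclohexa-1,5-dien-1-yl)propanoate, via diazonium chloride 4 (not isolated)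
Conditions: NaNO2 (1.05 equiv), 2 M aq HCl, 0 °C, 30 min; then NaHCO3 to pH 8, CH2Cl2 extraction, short silica plug, dark, below 20 °C
Reagents that add atoms: sodium nitrite, [Na+].[O-]N=O
Why: Classical diazotisation of an ortho-aminophenol, then deprotonation of the acidic hydroxydiazonium ion (pKa about 4), gives the neutral, extractable ortho-quinone diazide, and the cold dilute acid and bicarbonate spare the ester; no stereocentre is formed.

**Step 4**
Reactants: 5 methyl 3-(3-diazo-4-oxocyclohexa-1,5-dien-1-yl)propanoate; 6 methyl 3-(4-hydroxy-3-methoxyphenyl)propanoate (methyl dihydroferulate)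
Product: 8 methyl 3-[4-hydroxy-3-[2-methoxy-4-(3-methoxy-3-oxopropyl)phenoxy]phenyl]propanoate, via rhodium quinoid carbene 7 (not isolated)
Conditions: 6 (2.5 equiv), Rh2(esp)2 (1 mol %; esp = α,α,α',α'-tetramethyl-1,3-benzenedipropanoate), 4 Å MS, PhCF3, 60 °C, dark; 5 added by syringe pump over 4 h; excess 6 recovered
Reagents that add atoms: none
Why: Proposed new method: dirhodium-catalysed O–H insertion of a monocyclic ortho-quinone diazide into a hindered phenol, used as a diaryl ether synthesis, which has not been shown for this pair of partners. The nucleophilic diazo carbon of 5 binds an axial site of Rh2(esp)2 (two divalent rhodium centres) and N2 leaves to give the strongly electrophilic carbene 7. The phenol oxygen of 6 attacks the carbene carbon while its proton passes through a five-membered, hydrogen-bonded, ylide-like transition state to the neighbouring carbonyl oxygen, which is irreversible because it restores the benzene ring and frees the catalyst. The C–O bond can therefore form only at the carbon that carried N2, and the ortho OH of 8 arises unprotected. C–H attack on 6 is disfavoured because its para and one ortho position are blocked. Azo coupling is slow because 5 is far too weak a base to make phenolate from 6. The chelating esp ligand resists exchange by phenols. Slow addition of 5 to excess 6 holds back carbene dimerisation and a second insertion into the more hindered, internally hydrogen-bonded phenol of 8. The closest known reaction types are the dirhodium tetracarboxylate-catalysed O–H insertion of α-diazo carbonyl compounds into phenols and of 1,2-naphthoquinone diazides into aliphatic alcohols. No stereocentre is formed.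

**Step 5**
Reactants: 8 methyl 3-[4-hydroxy-3-[2-methoxy-4-(3-methoxy-3-oxopropyl)phenoxy]phenyl]propanoate
Product: 9 3-[3-[4-(2-carboxyethyl)-2-methoxyphenoxy]-4-hydroxyphenyl]propanoic acid
Conditions: LiOH·H2O (6 equiv), THF/H2O 3:1, rt, 4 h; then 1 M HCl to pH 2
Reagents that add atoms: lithium hydroxide, [Li+].[OH-]
Why: Ordinary ester saponification by acyl–oxygen cleavage hydrolyses both unhindered methyl esters, while the diaryl ether, aryl methyl ether and phenol are inert to aqueous hydroxide at room temperature; no stereocentre is formed.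

**Step 6**
Reactants: 9 3-[3-[4-(2-carboxyethyl)-2-methoxyphenoxy]-4-hydroxyphenyl]propanoic acid; 10 resorcinol
Product: 11 verbenachalcone
Conditions: 10 (4 equiv), BF3·OEt2 (neat, 0.3 M in 9), 85 °C, 2.5 h, under N2; then ice-water, EtOAc
Reagents that add atoms: none
Why: In this double Nencki-type Friedel–Crafts acylation BF3 activates each carboxylic acid, and resorcinol, by far the most nucleophilic arene present and used in excess, reacts at C4 (para to one OH, ortho to the other) to give the chelated 2,4-dihydroxyphenyl ketone, outrunning indanone closure and leaving the aryl methyl ether and diaryl ether intact; no stereocentre is formed.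

**Compound list**
1 | methyl 3-(4-hydroxyphenyl)propanoate | COC(=O)CCc1ccc(O)cc1 | starting material
2 | methyl 3-(4-hydroxy-3-nitrophenyl)propanoate | COC(=O)CCc1ccc(O)c([N+](=O)[O-])c1 | intermediate
3 | methyl 3-(3-amino-4-hydroxyphenyl)propanoate | COC(=O)CCc1ccc(O)c(N)c1 | intermediate
4 | 2-hydroxy-5-(3-methoxy-3-oxopropyl)benzenediazonium chloride | COC(=O)CCc1ccc(O)c([N+]#N)c1.[Cl-] | intermediate (not isolated)
5 | methyl 3-(3-diazo-4-oxocyclohexa-1,5-dien-1-yl)propanoate (ortho-quinone diazide) | COC(=O)CCC1=CC(=[N+]=[N-])C(=O)C=C1 | intermediate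
6 | methyl 3-(4-hydroxy-3-methoxyphenyl)propanoate (methyl dihydroferulate) | COC(=O)CCc1ccc(O)c(OC)c1 | starting material
7 | rhodium quinoid carbene: 5-(3-methoxy-3-oxopropyl)-2-oxocyclohexa-3,5-dien-1-ylidene bound through the carbene carbon to one rhodium of Rh2(esp)2 | COC(=O)CCC1=CC(=[Rh+2])C(=O)C=C1.[Rh+2].CC(C)(Cc1cccc(CC(C)(C)C(=O)[O-])c1)C(=O)[O-].CC(C)(Cc1cccc(CC(C)(C)C(=O)[O-])c1)C(=O)[O-] | intermediate (not isolated)
8 | methyl 3-[4-hydroxy-3-[2-methoxy-4-(3-methoxy-3-oxopropyl)phenoxy]phenyl]propanoate | COC(=O)CCc1ccc(O)c(Oc2ccc(CCC(=O)OC)cc2OC)c1 | intermediate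
9 | 3-[3-[4-(2-carboxyethyl)-2-methoxyphenoxy]-4-hydroxyphenyl]propanoic acid | OC(=O)CCc1ccc(O)c(Oc2ccc(CCC(=O)O)cc2OC)c1 | intermediate
10 | resorcinol (benzene-1,3-diol) | Oc1cccc(O)c1 | starting material
11 | verbenachalcone, 1-(2,4-dihydroxyphenyl)-3-[4-[5-[3-(2,4-dihydroxyphenyl)-3-oxopropyl]-2-hydroxyphenoxy]-3-methoxyphenyl]propan-1-one (achiral) | COc1cc(CCC(=O)c2ccc(O)cc2O)ccc1Oc1cc(CCC(=O)c2ccc(O)cc2O)ccc1O | target

**Total step count:** 6. **Longest linear sequence:** 6 steps (1 → 2 → 3 → 5 → 8 → 9 → 11).

**Three steps most likely to fail**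

**Step 4 (proposed new step).** The risks are azo coupling, carbene dimerisation, C–H arylation of 6, ring contraction of the carbene and over-insertion into 8. The fallback uses known chemistry, sets out from 1 and comes back at 8.
- Compound 1 is iodinated ortho to the OH group (N-iodosuccinimide, cat. TsOH, MeCN, rt) to methyl 3-(4-hydroxy-3-iodophenyl)propanoate F1.
- Benzylation (BnBr, K2CO3, DMF, rt) gives methyl 3-[4-(benzyloxy)-3-iodophenyl]propanoate F2.
- Ullmann-type coupling of F2 with 6 under conditions made for hindered partners (CuI, copper iodide, 10 mol %, picolinic acid 20 mol %, K3PO4, DMSO, 90 °C) gives methyl 3-[4-(benzyloxy)-3-[2-methoxy-4-(3-methoxy-3-oxopropyl)phenoxy]phenyl]propanoate F3.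
- Hydrogenolysis (H2, Pd/C, EtOAc/MeOH, rt) gives 8.

**Step 3.** The risks are oxidation of the aminophenol by nitrous acid, azo dye formation during the aqueous pH change and loss of the light- and heat-sensitive product on extraction. The fallback sets out from 3 and comes back at 5. It gives up the aqueous one-pot sequence and goes through an isolated, storable salt made without water.
- Compound 3 is diazotised with tBuONO and HBF4·OEt2 in THF at −10 °C.
- Et2O precipitates 2-hydroxy-5-(3-methoxy-3-oxopropyl)benzenediazonium tetrafluoroborate F4, which is filtered off and kept cold.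
- Just before use it is stirred with solid K2CO3 in CH2Cl2 at 0 °C and filtered to give a dry solution of 5.

**Step 6.** The risks are incomplete second acylation, indanone closure onto the methoxy ring and condensation of the product ketones with excess resorcinol. The fallback sets out from 8, skips 9 and comes back at 11. It replaces the electrophilic aromatic substitution by a nucleophilic aryl addition.
- Compound 8 is treated with MeNHOMe·HCl and iPrMgCl (THF, −15 °C; the phenol rides along as its magnesium phenoxide) to give the bis-Weinreb amide 3-[4-hydroxy-3-[2-methoxy-4-[3-[methoxy(methyl)amino]-3-oxopropyl]phenoxy]phenyl]-N-methoxy-N-methylpropanamide F5.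
- 1-Bromo-2,4-bis(benzyloxy)benzene and nBuLi (THF, −78 °C) give 2,4-bis(benzyloxy)phenyllithium F6.
- F6 is added (2.5 equiv) to F5, whose phenol has first been deprotonated with iPrMgCl (1 equiv). After an NH4Cl quench this gives the tetra-O-benzyl ether of verbenachalcone (all four resorcinol OH groups benzylated) F7.
- Hydrogenolysis (H2 1 atm, Pd/C, EtOAc/MeOH, rt) gives 11 without touching the electron-rich aryl ketones.

**Further compounds**
F1 | step 4 | methyl 3-(4-hydroxy-3-iodophenyl)propanoate | COC(=O)CCc1ccc(O)c(I)c1
F2 | step 4 | methyl 3-[4-(benzyloxy)-3-iodophenyl]propanoate | COC(=O)CCc1ccc(OCc2ccccc2)c(I)c1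
F3 | step 4 | methyl 3-[4-(benzyloxy)-3-[2-methoxy-4-(3-methoxy-3-oxopropyl)phenoxy]phenyl]propanoate | COC(=O)CCc1ccc(OCc2ccccc2)c(Oc2ccc(CCC(=O)OC)cc2OC)c1
F4 | step 3 | 2-hydroxy-5-(3-methoxy-3-oxopropyl)benzenediazonium tetrafluoroborate | COC(=O)CCc1ccc(O)c([N+]#N)c1.F[B-](F)(F)F
F5 | step 6 | 3-[4-hydroxy-3-[2-methoxy-4-[3-[methoxy(methyl)amino]-3-oxopropyl]phenoxy]phenyl]-N-methoxy-N-methylpropanamide | CON(C)C(=O)CCc1ccc(O)c(Oc2ccc(CCC(=O)N(C)OC)cc2OC)c1
F6 | step 6 | 2,4-bis(benzyloxy)phenyllithium | [Li]c1ccc(OCc2ccccc2)cc1OCc1ccccc1
F7 | step 6 | tetra-O-benzyl ether of verbenachalcone (all four resorcinol OH groups benzylated) | COc1cc(CCC(=O)c2ccc(OCc3ccccc3)cc2OCc2ccccc2)ccc1Oc1cc(CCC(=O)c2ccc(OCc3ccccc3)cc2OCc2ccccc2)ccc1O
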